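At early times the two runs at 85 °C already part. In the autumn run, with 59 mM of substrate, target leads after 3.00 h (24.7% against 12.9% of side product), whereas in the noon run, with 110 mM, side product leads after 8.00 h (44.2% against 18.7% of target).

| setting | autumn | spring | noon | north | north-east |
|---|---|---|---|---|---|
| substrate | 59 mM | 64 mM | 110 mM | 47 mM | 100 mM |
| reagent | 235 mM | 235 mM | 235 mM | 235 mM | 235 mM |
| initiator | 2.3 mM | 2.3 mM | 2.3 mM | 2.3 mM | 2.3 mM |
| temperature | 85 °C | 110 °C | 85 °C |  |  |
| remark | run made earlier | run made earlier | run made earlier | at 90 °C until 12 h, from then on at 130 °C | at 130 °C throughout |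
| time |  |  |  | 40 h | 40 h |

- autumn (time / h: target / %, side product / %): 3.00: 24.7, 12.9; 6.00: 44.6, 29.9; 12.0: 61.8, 36.6; 20.0: 64.9, 34.2; 40.0: 63.2, 35.5
- spring (time / h: target / %, side product / %): 1.33: 64.9, 33.6; 4.00: 62.7, 35.8; 8.00: 63.4, 34.4; 12.0: 63.2, 34.8; 15.0: 65.9, 35.3
- noon (time / h: target / %, side product / %): 8.00: 18.7, 44.2; 15.0: 36.5, 61.0; 25.0: 36.1, 64.1; 30.0: 37.6, 63.6; 40.0: 37.3, 63.1

(standard deviation of a reading: 1 percentage point)

- a species is counted by the substrate in it: one side product counts as two
- the earlier runs were read with a standard deviation of 1 percentage point

1. the flask that ends with the higher share of target in all that became target or side product, or "neither" when 2 percentage points or less lies between them (north / north-east / neither)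
2. share of target in all that became target or side product, north
3. share of target in all that became target or side product, north-east

Let Q be side product over target at the end, both counted by substrate, so that the share of target, the selectivity, is 1/(1 + Q). I take Q = 1, the symmetric case, as the zero of my scale. My rule of thumb is that Q grows as a power n of the substrate charge c, and the last readings give:

Q(autumn) = 0.562, Q(noon) = 1.69

n = ln(Q(noon)/Q(autumn)) / ln(110 mM/59 mM) = 1.77

c* = 81.7 mM

This c* is the break-even charge, the substrate charge at which target and side product end equal. The rule then reads Q = (c/c*)^n: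

north: Q = 0.376, share 72.7%

north-east: Q = 1.43, share 41.2%

The rule was read at one temperature, and the spring run shows its border. At 64 mM and 110 °C the rule gives Q = 0.649, a share of 60.6%, but the last reading gives 65.1%. The read Q is 0.826 of the rule's.

In the autumn run, target and side product together stand at 98.4% by 12.0 h, so I expect north to finish before its step and I keep its 72.7%. North-east runs at 130 °C, past the border, so I multiply its Q by that factor once and commit to 45.8%.

The forecast, on its own grounds, says “Final selectivity depends mainly on substrate loading”. It names north, with 74% (68% to 80%) for north and 45% (37% to 54%) for north-east.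

The simulation gives north, with 73.5% for north and 47.3% for north-east.

    initiator → 2 initiating radical (k = 2.10 × 10⁻⁴ min⁻¹, Ea = 113 kJ mol⁻¹)
    substrate + initiating radical → chain carrier (k = 15000 L mol⁻¹ s⁻¹, Ea = 41.0 kJ mol⁻¹)
    reagent + chain carrier → target + initiating radical (k = 1.50 × 10⁵ L mol⁻¹ min⁻¹, Ea = 41.0 kJ mol⁻¹)
    2 chain carrier → ended chains (k = 3.60 × 10⁸ L mol⁻¹ s⁻¹, Ea = 17.0 kJ mol⁻¹)
    substrate + target → side product (k = 0.0850 L mol⁻¹ min⁻¹, Ea = 79.0 kJ mol⁻¹)
    (constants at 90 °C)

North, with 47 mM of substrate, lies below c* and ends with target ahead, while north-east, with 100 mM, lies above it and ends with side product ahead. The difference in substrate charge is the main reason for the gap: with that difference taken away, north-east at north's substrate charge gives 78.7%. The temperature programme is a part of the picture that works against the gap: with that difference taken away, north-east falls to 41.7%, so its programme narrows the gap by 5.6 points. For the neighbour flask, north's recipe with 190 mM of substrate, the same c* gives Q = 4.45 and a share of 18.3%, and that flask ends at 20.6%.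

The readings are calculated with made-up constants; scatter was added.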